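The constants of this catalyst's round tell you what to count: turnovers.

common to all: substrate 25 mM; coupling partner 25.0 mM; free catalyst 3.5 mM; time 10 s

| run | temperature |
|---|---|
| south | 120 °C |
| west | 90 °C |
| north-west | 105 °C |

1. which flask leads in amount of target, in percent of the substrate charged ("all alike" within 1.5 percentage points) (south / west / north-west / all alike)
2. how much target is there at the end, in percent of the substrate charged: south
3. how much target is there at the end, in percent of the substrate charged: west
4. how much target is there at the end, in percent of the substrate charged: north-west

- percentages count the substrate that a species holds: one side product counts as two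
- the list of constants is for 90 °C, to be carried to other temperatures by the activation energies and enthalpies

    catalyst intermediate B ⇌ catalyst intermediate C (K1 = 0.71, k1 = 2.4 s⁻¹, Ea1 = 77.0 kJ mol⁻¹, ΔH1 = 13.0 kJ mol⁻¹)
    substrate + catalyst intermediate A → catalyst intermediate B (k2 = 35 L mol⁻¹ s⁻¹, Ea2 = 41.0 kJ mol⁻¹)
    catalyst intermediate A → spent catalyst (k3 = 0.063 s⁻¹, Ea3 = 91.0 kJ mol⁻¹)
    coupling partner + free catalyst → catalyst intermediate A (k4 = 35 L mol⁻¹ s⁻¹, Ea4 = 50.0 kJ mol⁻¹)
    substrate + target → side product (k5 = 1.0 L mol⁻¹ s⁻¹, Ea5 = 70.0 kJ mol⁻¹)
    catalyst intermediate C → free catalyst + target (k6 = 0.80 s⁻¹, Ea6 = 75.0 kJ mol⁻¹)
    (constants at 90 °C)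

The round runs like this. Coupling partner turns free catalyst into intermediate A, and substrate turns A into intermediate B. B exchanges with intermediate C, and C releases target and free catalyst. Two things go wrong: A can die to spent catalyst, and substrate can turn target into side product.

My reckoning, in rates:

1. Start rate in west. A catalyst waits 1.14 s for coupling partner and 1.14 s for substrate. It then spends about 3.01 s in the B and C pair, taking their exchange as quick. One round takes 5.30 s, so the start rate per catalyst is 0.189 s⁻¹.

2. What kills it. At A, capture runs at the capture constant times c(substrate), 0.875 s⁻¹, and death at 0.063 s⁻¹. Capture is faster than death, and their ratio is 13.9 in west. Call this ratio the turnover budget: the rounds one catalyst makes before it dies, its turnover number.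

3. South. Death has 50.0 kJ mol⁻¹ more activation energy than capture, the same as 50.0 kJ mol⁻¹. So the budget shrinks by the factor of that step, 3.5, to 3.93. The round shortens to 1.11 s.

4. Slowing. Budget times round gives the catalyst's life: 73.6 s in west, 4.34 s in south. The rate falls as exp(−t/life). By 10 s that factor is 0.873 in west and 0.100 in south. West reads long before its life ends, and south reads after.

5. The end. Summed up, that is 1.77 turnovers in west and 3.54 in south. These equal 24.7% and 49.5% of the substrate, as target made. This reckoning lets each catalyst run at full rate from the first second, though its first round takes 5.30 s. It also holds c(substrate) and c(coupling partner) at their charges. So I expect these figures to run high. South also loses target at 0.147 s⁻¹ at the start, against 0.0250 s⁻¹ in west. I give no figure for north-west, and my gross figures are not the net ones of the forecast.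

The forecast says 21% for south, 15% for west and 27% for north-west, so north-west leads. The middle flask, it says, “gives about three turnovers with moderate catalyst death and side-product loss”.

The simulation gives 20.8% for south, 15.9% for west and 26.8% for north-west, so north-west leads, as forecast.

South made 2.60 turnovers, counting target later lost to side product, against a starting budget of 3.93. By then 89.1% of its catalyst was spent. Take the death of intermediate A away and south ends at 51.2% instead of 20.8%. That is the largest single effect tried, not the whole story.

Now leave west until 40 s. Its life of 73.6 s gives 41.9% of the catalyst spent. The computed flask holds more, 48.1%, with substrate down to 30.4% and target at 42.0%.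

All constants stand for no real mixture; the flask was simulated.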